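**Plan**
Retrosynthesis: the three ArO–Si bonds are cut first, then all three N–C(=O) and all three C(=O)–Cα bonds together, which leads back to spermidine, three molecules of carbon monoxide and three molecules of one (E)-β-iodostyrene; the iodide is cut at its C=C bond to a 4-silyloxybenzaldehyde and iodoform.
Enabling feature: each amide carbonyl carbon lies between one spermidine nitrogen (N1, N5 or N10) and the α-carbon of a 4-oxygenated styryl group, so it can enter as carbon monoxide between an N–H and an alkenyl C–I bond.
Forward order: phenol silylation, Takai iodo-olefination, one-flask seven-component assembly of the triamide chain, global desilylation; no ring is formed and the three benzene rings are bought.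
Stereochemistry: there is no stereocentre; the three (E) double bonds are set in the olefination and carried through the carbonylation with retention.

Key step: step 3

Remark on the chemistry: spermidine is taken as the commercial free base, distilled from KOH before use, and the spent reductant of the Takai step is assumed to end, after aqueous work-up, as the simple trihalides of trivalent chromium.
Remark on the chemistry: the balanced equation of the key step is three molecules of iodide 4, one of spermidine 5, three of carbon monoxide 6 and three of Et3N giving one molecule of 8 and three of triethylammonium iodide; its Reactants line gives these equivalents and its line of atom-supplying reagents writes each structure once per molecule incorporated.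

**Route**

Step 1
Reactants: 1 4-hydroxybenzaldehyde
Product: 2 4-(tert-butyldimethylsilyloxy)benzaldehyde
Conditions: TBSCl (1.2 equiv), imidazole (2 equiv), DMF, 0 °C to rt
Reagents that add atoms: tert-butyldimethylsilyl chloride (TBSCl), CC(C)(C)[Si](C)(C)Cl
Why: Imidazole-promoted O-silylation of a phenol is fast and leaves the aldehyde untouched, and the aryl silyl ether keeps the acidic phenol away from the organochromium reagent of step 2 and from acyl-palladium in step 3.

Step 2
Reactants: 2 4-(tert-butyldimethylsilyloxy)benzaldehyde, 3 iodoform
Product: 4 (E)-tert-butyl[4-(2-iodovinyl)phenoxy]dimethylsilane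
Conditions: CrCl2 (6 equiv), CHI3 (2 equiv), THF/1,4-dioxane, 0 °C to rt, dark
Reagents that add atoms: iodoform (3), IC(I)I
Why: Takai iodo-olefination, in which divalent chromium reduces iodoform to a geminal dichromium species that adds to the aldehyde and eliminates from the less crowded adduct, which for aromatic aldehydes strongly favours the (E)-alkenyl iodide; the aryl silyl ether is inert to CrCl2.

Step 3
Reactants: 4 (E)-tert-butyl[4-(2-iodovinyl)phenoxy]dimethylsilane (3 equiv), 5 spermidine (1 equiv), 6 carbon monoxide (3 equiv)
Product: 8 N1,N5,N10-tris[(E)-3-(4-tert-butyldimethylsilyloxyphenyl)prop-2-enoyl]spermidine, via N1,N10-bis-acylated spermidine 7 (not isolated)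
Conditions: Pd(OAc)2 (5 mol% per C–I), Xantphos (6 mol%), CO balloon (1 atm), Et3N (6 equiv), DMF, 50 °C; 4 charged in 20% surplus (3.6 equiv), 5 added over 2 h by syringe pump
Reagents that add atoms: carbon monoxide (3 equiv), [C-]#[O+].[C-]#[O+].[C-]#[O+]; alkenyl iodide 4 (3 equiv), CC(C)(C)[Si](C)(C)Oc1ccc(/C=C/I)cc1.CC(C)(C)[Si](C)(C)Oc1ccc(/C=C/I)cc1.CC(C)(C)[Si](C)(C)Oc1ccc(/C=C/I)cc1
Why: Pd(OAc)2 is reduced in the flask to a zerovalent palladium–Xantphos complex that inserts into the alkenyl C–I bond of 4 with retention of the (E) geometry, carbon monoxide inserts into the Pd–C bond to give an (E)-cinnamoyl–palladium iodide, and an N–H of spermidine cleaves it to the amide while Et3N takes up HI and returns zerovalent palladium. This cycle turns over three times on each molecule of 5, so that three molecules of 4 and three of 6 are consumed and three C(α)–C(=O) and three C(=O)–N bonds are formed; the closest known reaction type is the Heck-type aminocarbonylation of iodoalkenes with primary and secondary amines, which is also known to convert diamines into bis-carboxamides. No ring is closed and no stereocentre is created; the (E) alkenes are fixed by the iodide and should persist because neither oxidative addition nor migratory insertion touches the double-bond geometry. The step needs exhaustive N-acylation: the two primary termini should react first to give diamide 7, and the slower secondary N5 is driven on by the surplus of 4, the warm temperature and the slow addition of 5, which also keeps the concentration of free chelating polyamine low so that it cannot displace the wide-bite-angle diphosphine from palladium. It also needs single rather than double insertion of carbon monoxide, which alkenyl acyl–palladium species under 1 atm with a chelating diphosphine are expected to give, and acylation at N rather than O, which the three silyl ethers secure.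

Step 4
Reactants: 8 N1,N5,N10-tris[(E)-3-(4-tert-butyldimethylsilyloxyphenyl)prop-2-enoyl]spermidine
Product: 9 N1,N5,N10-tri-(E)-p-coumaroylspermidine
Conditions: TBAF (3.3 equiv), AcOH (3.3 equiv), THF, 0 °C to rt, dim light
Reagents that add atoms: none
Why: Fluoride-mediated cleavage of aryl silyl ethers, driven by Si–F bond formation and buffered with AcOH so that no free phenoxide or basic fluoride can add to or isomerise the cinnamamides; the amides and (E)-alkenes are inert and light is excluded to prevent E to Z photoisomerisation.

**Compound list**
1 | 4-hydroxybenzaldehyde | O=Cc1ccc(O)cc1 | starting material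
2 | 4-(tert-butyldimethylsilyloxy)benzaldehyde | CC(C)(C)[Si](C)(C)Oc1ccc(C=O)cc1 | intermediate
3 | iodoform (triiodomethane) | IC(I)I | starting material
4 | (E)-tert-butyl[4-(2-iodovinyl)phenoxy]dimethylsilane | CC(C)(C)[Si](C)(C)Oc1ccc(/C=C/I)cc1 | intermediate
5 | spermidine, N1-(3-aminopropyl)butane-1,4-diamine | NCCCCNCCCN | starting material
6 | carbon monoxide | [C-]#[O+] | starting material
7 | N1,N10-bis[(E)-3-(4-tert-butyldimethylsilyloxyphenyl)prop-2-enoyl]spermidine, central N5–H free, formed in the flask and not isolated | CC(C)(C)[Si](C)(C)Oc1ccc(/C=C/C(=O)NCCCCNCCCNC(=O)/C=C/c2ccc(O[Si](C)(C)C(C)(C)C)cc2)cc1 | intermediate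
8 | N1,N5,N10-tris[(E)-3-(4-tert-butyldimethylsilyloxyphenyl)prop-2-enoyl]spermidine | CC(C)(C)[Si](C)(C)Oc1ccc(/C=C/C(=O)NCCCCN(CCCNC(=O)/C=C/c2ccc(O[Si](C)(C)C(C)(C)C)cc2)C(=O)/C=C/c2ccc(O[Si](C)(C)C(C)(C)C)cc2)cc1 | intermediate
9 | N1,N5,N10-tri-(E)-p-coumaroylspermidine, all three alkenes (E) | O=C(/C=C/c1ccc(O)cc1)NCCCCN(CCCNC(=O)/C=C/c1ccc(O)cc1)C(=O)/C=C/c1ccc(O)cc1 | target

**Count**
Total steps: 4. Longest linear sequence: 4 steps (1 → 2 → 4 → 8 → 9); spermidine, iodoform and carbon monoxide enter as bought.

**Steps most likely to fail**

First, step 3. Palladium may be sequestered by the chelating polyamine, and acylation may stall at the hindered central nitrogen, leaving mixtures of partly acylated amines. The fallback sets out from 4 and comes back at 8, and it separates carbonylation from amide formation. Iodide 4 is carbonylated with 2,4,6-trichlorophenyl formate as a crystalline carbon monoxide surrogate (Pd(OAc)2, Xantphos, Et3N, toluene, rt) to give 2,4,6-trichlorophenyl (E)-3-(4-tert-butyldimethylsilyloxyphenyl)prop-2-enoate F1. This active ester is purified and then used in slight surplus (3.3 equiv) against spermidine 5 with Et3N and catalytic DMAP in THF at rt to 45 °C, which should acylate all three nitrogens and give 8 without the polyamine ever meeting palladium.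

Second, step 2. The E/Z selectivity of the chromium-mediated olefination may erode, and the Z-iodide would be carried into the carbonylation. The fallback sets out from 2 and comes back at 4, and it builds the alkene by syn-hydrometalation of an alkyne. Corey–Fuchs reaction of 2 (CBr4, PPh3, CH2Cl2, 0 °C) should give tert-butyl[4-(2,2-dibromovinyl)phenoxy]dimethylsilane F2. Treatment with n-BuLi (2.1 equiv, THF, −78 °C, then aqueous NH4Cl) should give tert-butyl(4-ethynylphenoxy)dimethylsilane F3. Hydrozirconation with Cp2Zr(H)Cl in THF at rt gives by syn-addition the (E)-alkenylzirconocene chloride F4, which is not isolated and is cleaved with I2 at 0 °C with retention to give 4 as a single geometric isomer.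

Third, step 4. The cinnamamides may isomerise from E to Z under light or base during triple desilylation, and the polar triphenol may be lost while it is separated from ammonium salts. The fallback sets out from 4 and comes back at 9, and it moves the desilylation ahead of the coupling, onto a small non-polar molecule. Iodide 4 is treated with TBAF/AcOH in THF at 0 °C to give (E)-4-(2-iodovinyl)phenol F5, which is used at once. F5 (3.6 equiv) is submitted with spermidine 5 and carbon monoxide 6 to the conditions of step 3 with additional Et3N, which should give 9 directly. The amines should outcompete the phenol for acyl-palladium, and any aryl ester formed is itself an acylating agent toward the remaining amine.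

**Further compounds**
F1 | step 3 | 2,4,6-trichlorophenyl (E)-3-(4-tert-butyldimethylsilyloxyphenyl)prop-2-enoate | CC(C)(C)[Si](C)(C)Oc1ccc(/C=C/C(=O)Oc2c(Cl)cc(Cl)cc2Cl)cc1
F2 | step 2 | tert-butyl[4-(2,2-dibromovinyl)phenoxy]dimethylsilane | CC(C)(C)[Si](C)(C)Oc1ccc(C=C(Br)Br)cc1
F3 | step 2 | tert-butyl(4-ethynylphenoxy)dimethylsilane | CC(C)(C)[Si](C)(C)Oc1ccc(C#C)cc1
F4 | step 2 | chlorobis(cyclopentadienyl)[(E)-2-(4-tert-butyldimethylsilyloxyphenyl)vinyl]zirconium, not isolated | CC(C)(C)[Si](C)(C)Oc1ccc(/C=C/[Zr](Cl)(C2C=CC=C2)C2C=CC=C2)cc1
F5 | step 4 | (E)-4-(2-iodovinyl)phenol | Oc1ccc(/C=C/I)cc1
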